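## Retrosynthetic overview

1. Target ⇐ unmasking of the α-methylene lactone (Mannich base) and of the C6 hydroxyl (tert-butyl carbonate) ⇐ C9 acylation ⇐ face-selective syn-dihydroxylation of a (Z)-C9=C10 cyclodecene.
2. Ten-membered ring and lactone ⇐ four-carbon radical ring expansion of a fully substituted cyclohexanone (ring B, C5–C10) carrying a pent-4-enyl chain on C10 and a C8–C9 epoxide: C4–C5 is made, C5–C10 is broken, the epoxide opens.
3. Ring B ⇐ Michael addition / enolate hydroxylation on a γ,δ-epoxy enone ⇐ catalytic asymmetric epoxidation of a 6,6-disubstituted cyclohexa-2,4-dienone ⇐ 2-methylcyclohex-2-enone + 5-bromopent-1-ene.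
4. Ring order: six-membered ring B (commercial enone) → ten-membered carbocycle (ring expansion) → γ-lactone (same step).

Assumption: the target's numbering (ring carbons C1–C10, lactone carbons C11–C13, methyls C14/C15; target = 4S,6S,7S,8R,9S,10R) is used for all intermediates. C10 (erased in step 6) and C11 (erased in step 9) are carried as epimer mixtures and are left undefined in the SMILES.

## Route

Step 1
Reactants: 1 2-methylcyclohex-2-en-1-one; 2 5-bromopent-1-ene
Product: 4 rac-2-methyl-2-(pent-4-en-1-yl)cyclohex-3-en-1-one, via potassium dienolate 3 (not isolated)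
Conditions: t-BuOK (1.05 equiv), t-BuOH–THF, 0 °C; then 2, NaI (10 mol %), 0 °C to rt
Reagents that add atoms: none
Why: Thermodynamic γ-deprotonation gives the extended dienolate, which alkylates at the α-carbon (deconjugative α-alkylation of an enone) to build quaternary C10; its configuration is irrelevant because C10 becomes a radical in step 6.

Step 2
Reactants: 4 rac-2-methyl-2-(pent-4-en-1-yl)cyclohex-3-en-1-one
Product: 6 rac-6-methyl-6-(pent-4-en-1-yl)cyclohexa-2,4-dien-1-one, via lithium enolate 5 (not isolated)
Conditions: LiN(i-Pr)2, THF, −78 °C; then N-tert-butylbenzenesulfinimidoyl chloride, −78 °C; used at once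
Reagents that add atoms: none
Why: Mukaiyama dehydrogenation of the only possible (C6) enolate gives the linear dienone at −78 °C, cold enough to avoid Diels–Alder dimerisation of the blocked 2,4-dienone.

Step 3
Reactants: 6 rac-6-methyl-6-(pent-4-en-1-yl)cyclohexa-2,4-dien-1-one
Product: 7 (8R,9S)-γ,δ-epoxy enone [(1S,6R)-2-methyl-2-(pent-4-en-1-yl)-7-oxabicyclo[4.1.0]hept-4-en-3-one; 1:1 at C10]
Conditions: (R,R)-[N,N'-bis(3,5-di-tert-butylsalicylidene)-1,2-cyclohexanediamine]MnCl (5 mol %), mCPBA (1.5 equiv), N-methylmorpholine N-oxide (5 equiv), CH2Cl2, −78 °C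
Reagents that add atoms: mCPBA, O=C(OO)c1cccc(Cl)c1
Why: Jacobsen–Katsuki epoxidation selects the electron-richer cis-disubstituted γ,δ-alkene conjugated to the enone and sets C8 (R) and C9 under catalyst control (sense assigned by analogy with indene, which gives the (1R,2S)-oxide with this catalyst enantiomer); the Me/CH2R pair on C10 offers no substrate bias, so both C10 epimers form and are carried on together.

Step 4
Reactants: 8 methyl acrylate; 9 dimethylamine
Product: 10 methyl 3-(dimethylamino)propanoate
Conditions: Me2NH (2 M in MeOH), 0 °C to rt; distil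
Reagents that add atoms: none
Why: Aza-Michael addition gives the Mannich-base form of the acrylate α-anion, which carries no alkene through the hydrogen-atom-transfer and osmium steps.

Step 5
Reactants: 7 (8R,9S)-γ,δ-epoxy enone; 10 methyl 3-(dimethylamino)propanoate
Product: 14 ring B ketone with (6S)-OBoc and the C7 amino-ester arm and the (8R,9S)-epoxide (C10/C11 epimer mixture), via lithium ester enolate 11 (not isolated), via lithium ketone enolate 12 (not isolated), via lithium alkoxide 13 (not isolated)
Conditions: 10, LiN(i-Pr)2, THF, −78 °C; then 7, DMPU, −78 °C; then 2-(phenylsulfonyl)-3-phenyloxaziridine, −78 °C; then Boc2O, −78 to 0 °C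
Reagents that add atoms: 2-(phenylsulfonyl)-3-phenyloxaziridine, O=S(=O)(c1ccccc1)N1OC1c1ccccc1; di-tert-butyl dicarbonate, CC(C)(C)OC(=O)OC(=O)OC(C)(C)C
Why: Michael addition (1,2-attack is blocked by the neopentyl carbonyl) occurs anti to the epoxide and sets C7, Davis hydroxylation of the resulting enolate occurs anti to the new C7 arm and sets C6 (all-trans C6/C7/C8 as in the target), and the alkoxide is capped in situ as a carbonate so that C6 carries an electron-poor acyloxy group in step 6.

Step 6
Reactants: 14 ring B ketone (Boc carbonate)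
Product: 16 (Z)-cyclodec-9-en-5-one 12,8-lactone with 4S methyl and 6-OBoc and C11 CH2NMe2 arm, via ring-expanded hydroxy ester 15 (not isolated)
Conditions: Fe(acac)3 (30 mol %), PhSiH3 (1.3 equiv, slow addition), degassed EtOH (0.01 M), 60 °C; then 2-hydroxypyridine (10 mol %), toluene, 60 °C to complete lactonisation
Reagents that add atoms: none
Why: Proposed new method: iron-hydride hydrogen-atom transfer to the terminal alkene gives the secondary C4 radical, which adds 6-exo to the C5 ketone through a chair transition state (C4 methyl equatorial, ring B held by its equatorial C6/C7 groups, so both C10 epimers give 4S); the bicyclic alkoxy radical then undergoes β-scission of C5–C10 to the tertiary C10 radical (the C6 carbonate disfavours the competing C5–C6 scission), which is trapped irreversibly by opening of the adjacent epoxide to give the less strained (Z)-C9=C10 alkene and a C8 alkoxy radical that is reduced and lactonises; the closest known reactions are the Dowd–Beckwith ring expansion of haloalkyl β-keto esters, the iron-mediated hydrogen-atom-transfer alkene–ketone cyclisation and radical epoxide fragmentation.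

Step 7
Reactants: 16 (Z)-cyclodecenone lactone
Product: 17 (9S,10R)-9,10-diol
Conditions: OsO4 (2 mol %), (DHQ)2PHAL (5 mol %), N-methylmorpholine N-oxide (1.5 equiv), acetone–H2O 5:1, 0 °C
Reagents that add atoms: OsO4, O=[Os](=O)(=O)=O; N-methylmorpholine N-oxide, C[N+]1([O-])CCOCC1; water, O
Why: Syn-dihydroxylation (Upjohn conditions with a Sharpless ligand): allylic 1,3-strain with the cis C1 puts H8 in the alkene plane, the ring (C7 side) blocks the inner face, and osmium adds to the outer face syn to O8, which with 8S gives 9S,10R; the DHQ ligand is the matched one by the Sharpless mnemonic.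

Step 8
Reactants: 17 (9S,10R)-9,10-diol; 18 3-methylbutanoyl chloride (isovaleryl chloride)
Product: 19 C9 isovalerate
Conditions: 18 (1.5 equiv), pyridine, DMAP (10 mol %), CH2Cl2, 0 °C to rt
Reagents that add atoms: none
Why: Nucleophilic-catalysed acylation takes the only free secondary hydroxyl (C9); the tertiary C10 hydroxyl does not react and C6 is still protected.

Step 9
Reactants: 19 C9 isovalerate
Product: 21 O6-Boc-protected target, via trimethylammonium iodide 20 (not isolated)
Conditions: MeI (10 equiv), MeOH, rt; then NaHCO3 (aq)–EtOAc, rt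
Reagents that add atoms: none
Why: Exhaustive N-methylation followed by mild E1cB (Hofmann-type) elimination of the Mannich base unveils the α-methylene-γ-butyrolactone and removes the C11 stereocentre.

Step 10
Reactants: 21 O6-Boc-protected target
Product: 22 target (CNP0240128.1)
Conditions: CF3CO2H–CH2Cl2 1:4, 0 °C, 30 min; NaHCO3 work-up
Reagents that add atoms: none
Why: Acidolysis of the tert-butyl carbonate frees the C6 hydroxyl; the isovalerate, lactone and C10 tertiary alcohol (ionisation disfavoured by the adjacent acyloxy group) survive.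

## Compound list

1 | 2-methylcyclohex-2-en-1-one | CC1=CCCCC1=O | starting material
2 | 5-bromopent-1-ene | C=CCCCBr | starting material
3 | potassium 2-methylcyclohexa-1,3-dien-1-olate (extended dienolate of 1) | CC1=C([O-])CCC=C1.[K+] | intermediate
4 | rac-2-methyl-2-(pent-4-en-1-yl)cyclohex-3-en-1-one | C=CCCCC1(C)C=CCCC1=O | intermediate
5 | lithium 6-methyl-6-(pent-4-en-1-yl)cyclohexa-1,4-dien-1-olate (enolate of 4) | C=CCCCC1(C)C=CCC=C1[O-].[Li+] | intermediate
6 | rac-6-methyl-6-(pent-4-en-1-yl)cyclohexa-2,4-dien-1-one | C=CCCCC1(C)C=CC=CC1=O | intermediate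
7 | (1S,6R)-2-methyl-2-(pent-4-en-1-yl)-7-oxabicyclo[4.1.0]hept-4-en-3-one, i.e. (8R,9S)-epoxy enone, 1:1 epimers at C10 | C=CCCCC1(C)C(=O)C=C[C@H]2O[C@@H]12 | intermediate
8 | methyl acrylate | C=CC(=O)OC | starting material
9 | dimethylamine | CNC | starting material
10 | methyl 3-(dimethylamino)propanoate | CN(C)CCC(=O)OC | intermediate
11 | lithium enolate of 10 | CN(C)CC=C(OC)[O-].[Li+] | intermediate
12 | lithium C5 enolate of the Michael adduct (C7 arm anti to the epoxide) | C=CCCCC1(C)C([O-])=C[C@H](C(CN(C)C)C(=O)OC)[C@H]2O[C@@H]12.[Li+] | intermediate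
13 | lithium alkoxide of the (6S)-α-hydroxy ketone | C=CCCCC1(C)C(=O)[C@@H]([O-])[C@H](C(CN(C)C)C(=O)OC)[C@H]2O[C@@H]12.[Li+] | intermediate
14 | ring B ketone: C5 ketone, (6S)-OBoc, C7 arm CH(CO2Me)CH2NMe2, (8R,9S)-epoxide, C10 methyl and pent-4-enyl; C6/C7/C8 arranged as in the target; C10/C11 epimer mixture | C=CCCCC1(C)C(=O)[C@@H](OC(=O)OC(C)(C)C)[C@H](C(CN(C)C)C(=O)OC)[C@H]2O[C@@H]12 | intermediate
15 | ring-expanded hydroxy ester: (Z)-cyclodec-9-en-5-one with 4S methyl, 6-OBoc, C7 amino-ester arm, free 8-OH; C11 epimers | C/C1=C/[C@H](O)[C@@H](C(CN(C)C)C(=O)OC)[C@H](OC(=O)OC(C)(C)C)C(=O)[C@@H](C)CCC1 | intermediate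
16 | (Z)-cyclodec-9-en-5-one trans-fused 12,8-lactone with 4S methyl, 6-OBoc, C11 CH2NMe2; C11 epimers | C/C1=C/[C@@H]2OC(=O)C(CN(C)C)[C@H]2[C@H](OC(=O)OC(C)(C)C)C(=O)[C@@H](C)CCC1 | intermediate
17 | (9S,10R)-9,10-diol of 16 | CN(C)CC1C(=O)O[C@@H]2[C@@H]1[C@H](OC(=O)OC(C)(C)C)C(=O)[C@@H](C)CCC[C@@](C)(O)[C@H]2O | intermediate
18 | 3-methylbutanoyl chloride (isovaleryl chloride) | CC(C)CC(=O)Cl | starting material
19 | C9 isovalerate of 17 | CN(C)CC1C(=O)O[C@@H]2[C@@H]1[C@H](OC(=O)OC(C)(C)C)C(=O)[C@@H](C)CCC[C@@](C)(O)[C@H]2OC(=O)CC(C)C | intermediate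
20 | trimethylammonium iodide of 19 | C[N+](C)(C)CC1C(=O)O[C@@H]2[C@@H]1[C@H](OC(=O)OC(C)(C)C)C(=O)[C@@H](C)CCC[C@@](C)(O)[C@H]2OC(=O)CC(C)C.[I-] | intermediate
21 | O6-tert-butoxycarbonyl derivative of the target | C=C1C(=O)O[C@@H]2[C@@H]1[C@H](OC(=O)OC(C)(C)C)C(=O)[C@@H](C)CCC[C@@](C)(O)[C@H]2OC(=O)CC(C)C | intermediate
22 | CNP0240128.1 (4S,6S,7S,8R,9S,10R) | C=C1C(=O)O[C@@H]2[C@@H]1[C@H](O)C(=O)[C@@H](C)CCC[C@@](C)(O)[C@H]2OC(=O)CC(C)C | target

## Step count and risks

Total: 10 steps. Longest linear sequence: 9 steps (steps 1–3 and 5–10; step 4 is a one-step side branch).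

The three steps most likely to fail:

Step 6 (the proposed new ring expansion). Three things can go wrong: the bicyclic alkoxy radical may be reduced before it fragments, the product's trisubstituted alkene may be reduced by further hydrogen-atom transfer (hence limited silane and high dilution), or some E alkene may form. The fallback uses known chemistry and sets out from 14. The same iron/silane conditions, run to the stage where the cascade stops after ketone addition (the established hydrogen-atom-transfer alkene–ketone cyclisation), give the cis-fused epoxy decalinol F3. Its tertiary alcohol, with the amine held as the trifluoroacetate salt, is then fragmented under classical hypoiodite alkoxy-radical conditions (PhI(OAc)2, I2, visible light, CH2Cl2, then Na2S2O3). β-Scission, epoxide opening and lactonisation via 15 bring the material back to the route at 16.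

Step 5 (one-pot Michael addition / hydroxylation / carbonate formation). Risks are 1,2-addition, imine–aldol capture of the lithium enolate by the oxaziridine by-product, and incomplete trapping. The fallback sets out from 7 and 10 and replaces the enolate oxidation by silyl enol ether chemistry. The Michael enolate is quenched with Me3SiCl and isolated as the trimethylsilyl enol ether F1. This is oxidised as its camphorsulfonate salt with dimethyldioxirane at −78 °C (Rubottom oxidation) to the α-hydroxy ketone F2. F2 is converted with Boc2O/DMAP into 14, where the route is rejoined.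

Step 7 (facial selectivity of the dihydroxylation). If osmium attacks the inner face, the 9,10-diastereomer is wrong. The fallback sets out from 16 and uses a Woodward–Prévost sequence, which delivers the cis-diol monoester on the face opposite to the one first attacked by the electrophile. I2 and AgO2CCH2CH(CH3)2 in wet 3-methylbutanoic acid give the trans iodo isovalerate F4 (isovalerate on C10, iodide on C9). Silver-assisted displacement of iodide through the dioxolanylium ion, hydrolysis and tertiary-to-secondary acyl migration then give 19 directly. The route is rejoined there, and steps 7 and 8 are bypassed.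

Further compounds

F1 | step 5 | trimethylsilyl enol ether of the Michael adduct (C5 OSiMe3, C5=C6; C10/C11 epimers) | C=CCCCC1(C)C(O[Si](C)(C)C)=C[C@H](C(CN(C)C)C(=O)OC)[C@H]2O[C@@H]12
F2 | step 5 | (6S)-α-hydroxy ketone (free alcohol of 13) | C=CCCCC1(C)C(=O)[C@@H](O)[C@H](C(CN(C)C)C(=O)OC)[C@H]2O[C@@H]12
F3 | step 6 | cis-fused epoxy decalinol (C4–C5 bond formed, 4S methyl, tertiary 5-OH, epoxide intact; C5/C10/C11 epimers) | C[C@H]1CCCC2(C)[C@@H]3O[C@@H]3[C@@H](C(CN(C)C)C(=O)OC)[C@H](OC(=O)OC(C)(C)C)C12O
F4 | step 7 | trans iodo isovalerate of 16 (10-O-isovaleryl, 9-iodo) | CN(C)CC1C(=O)O[C@@H]2[C@@H]1[C@H](OC(=O)OC(C)(C)C)C(=O)[C@@H](C)CCC[C@@](C)(OC(=O)CC(C)C)[C@@H]2I
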